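**Retrosynthetic overview**
- The target is disconnected at the C15–O bond of the side chain: enantioselective Markovnikov addition of acetic acid across the terminal alkene of a 2‑(hexadec‑15‑enyl)‑3‑methylmaleic anhydride. This is the last step and sets the only stereocenter, (S).
- The anhydride ring (the only ring) comes from C–O ring closure of the cis‑diacid, itself from the dimethyl maleate.
- The tetrasubstituted maleate comes from a one‑pot syn‑carbocupration of dimethyl acetylenedicarboxylate with a C16 alkylcopper, followed by methylation.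
- The C16 chain comes from a C11 + C5 copper‑catalysed Grignard coupling of 11‑bromoundec‑1‑ene with 1‑bromo‑5‑chloropentane.
- Ring order: the anhydride ring is closed in step 3, before the stereocenter is installed in step 4.

The new step uses a single antipode of the catalyst; which antipode gives the (S)‑acetate is fixed by one small run on 12 (chiral HPLC against material from the step‑4 fallback), and both antipodes are commercial.

**Step 1**
Reactants: 1 (11‑bromoundec‑1‑ene) and 2 (1‑bromo‑5‑chloropentane)
Product: 4 16‑chlorohexadec‑1‑ene, via undec‑10‑enylmagnesium bromide 3 (not isolated)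
Conditions: Mg, THF, 40 °C; then added to 2 (1.2 equiv), Li2CuCl4 (3 mol %), THF, −10 °C → rt
Reagents that add atoms: none
Why: Kochi‑type (Li2CuCl4‑catalysed) sp3–sp3 Grignard cross‑coupling reacts far faster at the C–Br than at the C–Cl end of 2 and ignores the remote terminal alkene, so the C16 chain forms in one pot with the chloride kept for the next Grignard formation; no stereocenter is formed.

**Step 2**
Reactants: 4 (16‑chlorohexadec‑1‑ene) and 5 (dimethyl but‑2‑ynedioate)
Product: 9 dimethyl 2‑(hexadec‑15‑enyl)‑3‑methylmaleate, via hexadec‑15‑enylmagnesium chloride 6 (not isolated), via hexadec‑15‑enylcopper 7 (not isolated), via vinylcopper adduct 8 (not isolated)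
Conditions: Mg, I2 (cat.), THF, reflux; CuBr·SMe2 (1.05 equiv), THF, −40 °C; 5 (0.9 equiv), −78 °C; then HMPA, MeI (4 equiv), −78 °C → rt
Reagents that add atoms: iodomethane, CI
Why: Syn‑carbocupration of the acetylenic diester by the monoalkylcopper, followed by C‑methylation of the vinylcopper with retention (three‑component carbometalation–alkylation), gives the tetrasubstituted cis‑diester directly while the remote alkene is untouched; no stereocenter is formed.

**Step 3**
Reactants: 9 (dimethyl 2‑(hexadec‑15‑enyl)‑3‑methylmaleate)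
Product: 12 3‑(hexadec‑15‑en‑1‑yl)‑4‑methylfuran‑2,5‑dione, via dilithium 2‑(hexadec‑15‑enyl)‑3‑methylmaleate 10 (not isolated), via 2‑(hexadec‑15‑enyl)‑3‑methylmaleic acid 11 (not isolated)
Conditions: LiOH (6 equiv), THF–MeOH–H2O, 45 °C; then 2 M HCl to pH 1, rt
Reagents that add atoms: lithium hydroxide, [Li+].[OH-] (its oxygen replaces the methoxy oxygens and supplies one ring oxygen)
Why: Ester saponification followed by acidification, on which a 2,3‑dialkylmaleic acid closes spontaneously to the five‑membered anhydride by intramolecular C–O bond formation (cyclodehydration) because the cis‑alkene holds the two carboxyl groups together; the isolated terminal alkene is inert and no stereocenter is formed.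

**Step 4**
Reactants: 12 (3‑(hexadec‑15‑en‑1‑yl)‑4‑methylfuran‑2,5‑dione)
Product: 13 (2S)‑16‑(4‑methyl‑2,5‑dioxo‑2,5‑dihydrofuran‑3‑yl)hexadecan‑2‑yl acetate
Conditions: trans‑N,N'‑bis(3,5‑di‑tert‑butylsalicylidene)‑1,2‑cyclohexanediaminocobalt (divalent cobalt, 5 mol %, the enantiomer that gives (S)‑13), AcOH (5 equiv), N‑fluoro‑2,4,6‑trimethylpyridinium tetrafluoroborate (1.5 equiv), (Me2SiH)2O (1.5 equiv), 4 Å MS, PhCF3, −20 °C
Reagents that add atoms: acetic acid, CC(=O)O
Why: Proposed new method: an intermolecular, enantioselective Markovnikov hydroacetoxylation of an unactivated terminal alkene (methyl versus n‑alkyl discrimination, not yet demonstrated), in which the divalent cobalt salen complex is oxidised by the N‑fluoropyridinium salt and turned by the silane into a trivalent cobalt hydride, hydrogen‑atom transfer to the terminal CH2 gives the secondary C15 radical (Markovnikov by radical stability; the hindered, electron‑poor ring alkene is not attacked), the radical is captured by divalent cobalt and oxidised to a catalyst‑bound tetravalent sec‑alkylcobalt whose two diastereomers interconvert by reversible Co–C homolysis, and acetic acid displaces cobalt with inversion (SN2‑type) in the enantio‑determining C–O bond formation, the chiral salen cleft letting the diastereomer that leads to the (S)‑acetate react faster (dynamic kinetic resolution); the closest known reaction type is the racemic cobalt‑salen hydrogen‑atom‑transfer/radical‑polar‑crossover Markovnikov hydroalkoxylation and hydroacyloxylation of unactivated alkenes and its enantioselective ring‑forming (intramolecular) versions.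

**Compound list**
1 | 11‑bromoundec‑1‑ene | C=CCCCCCCCCCBr | starting material
2 | 1‑bromo‑5‑chloropentane | ClCCCCCBr | starting material
3 | undec‑10‑enylmagnesium bromide | C=CCCCCCCCCC[Mg]Br | intermediate (not isolated)
4 | 16‑chlorohexadec‑1‑ene | C=CCCCCCCCCCCCCCCCl | intermediate
5 | dimethyl but‑2‑ynedioate | COC(=O)C#CC(=O)OC | starting material
6 | hexadec‑15‑enylmagnesium chloride | C=CCCCCCCCCCCCCCC[Mg]Cl | intermediate (not isolated)
7 | hexadec‑15‑enylcopper (as its SMe2·MgBrCl complex) | C=CCCCCCCCCCCCCCC[Cu] | intermediate (not isolated)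
8 | vinylcopper adduct, dimethyl 2‑cuprio‑3‑(hexadec‑15‑enyl)maleate (alkyl and Cu cis) | C=CCCCCCCCCCCCCCC/C(C(=O)OC)=C(\[Cu])C(=O)OC | intermediate (not isolated)
9 | dimethyl 2‑(hexadec‑15‑enyl)‑3‑methylmaleate [dimethyl (2Z)‑2‑(hexadec‑15‑en‑1‑yl)‑3‑methylbut‑2‑enedioate] | C=CCCCCCCCCCCCCCC/C(C(=O)OC)=C(\C)C(=O)OC | intermediate
10 | dilithium 2‑(hexadec‑15‑enyl)‑3‑methylmaleate | [Li+].[Li+].C=CCCCCCCCCCCCCCC/C(C(=O)[O-])=C(\C)C(=O)[O-] | intermediate (not isolated)
11 | 2‑(hexadec‑15‑enyl)‑3‑methylmaleic acid | C=CCCCCCCCCCCCCCC/C(C(=O)O)=C(\C)C(=O)O | intermediate (not isolated)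
12 | 3‑(hexadec‑15‑en‑1‑yl)‑4‑methylfuran‑2,5‑dione | C=CCCCCCCCCCCCCCCC1=C(C)C(=O)OC1=O | intermediate
13 | (2S)‑16‑(4‑methyl‑2,5‑dioxo‑2,5‑dihydrofuran‑3‑yl)hexadecan‑2‑yl acetate | CC(=O)O[C@@H](C)CCCCCCCCCCCCCCC1=C(C)C(=O)OC1=O | target

**Totals**
Total step count: 4. Longest linear sequence: 4 (1 → 4 → 9 → 12 → 13).

**Three steps most likely to fail**

Step 4 (the proposed new step). The risks are insufficient enantioselectivity (methyl versus long alkyl), unknown sense of induction, alkene isomerisation by reversible hydrogen‑atom transfer leading to regioisomeric acetates, and fluoride or water capture instead of acetate. The fallback uses known chemistry, sets out from 12 and comes back at 13. Tsuji–Wacker oxidation of 12 (PdCl2, CuCl, O2, DMF–H2O, rt) gives the methyl ketone 3‑methyl‑4‑(15‑oxohexadecyl)furan‑2,5‑dione F1. A Prelog‑selective alcohol dehydrogenase (for example ADH‑A of Rhodococcus ruber, NADH recycled with 2‑propanol, phosphate buffer pH 7; acidic work‑up re‑closes any opened anhydride) reduces it to 3‑[(15S)‑15‑hydroxyhexadecyl]‑4‑methylfuran‑2,5‑dione F2. Acetylation (Ac2O, pyridine, rt) then gives 13.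

Step 2. The risks are sluggish Grignard formation from the primary chloride, incomplete methylation of the vinylcopper (giving the protonated 2‑alkylmaleate), and partial loss of the cis geometry on warming. The fallback sets out from 6 and comes back at 12. Inverse addition of 6 to diethyl oxalate (THF, −78 °C, HCl quench) gives ethyl 2‑oxooctadec‑17‑enoate F3. Reformatsky addition of ethyl 2‑bromopropanoate (Zn, THF, reflux) gives diethyl 2‑(hexadec‑15‑en‑1‑yl)‑2‑hydroxy‑3‑methylbutanedioate F4 (diastereomer mixture, of no consequence). Saponification (KOH, EtOH–H2O) gives 2‑(hexadec‑15‑en‑1‑yl)‑2‑hydroxy‑3‑methylbutanedioic acid F5. Heating F5 in Ac2O, then Et3N, closes the anhydride ring and eliminates the tertiary oxygen inside the ring, so only the cis (maleic) anhydride 12 can result.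

Step 1. The risks are Wurtz homocoupling of the Grignard reagent and separation of 4 from the C22 diene and from excess 2. The fallback sets out from 1 (and 2) and comes back at 4. Displacement of 1 with PhSO2Na (DMF, 60 °C) gives (undec‑10‑en‑1‑ylsulfonyl)benzene F6. Lithiation (n‑BuLi, THF, −78 °C) and alkylation with 2 at its bromide end gives [(16‑chlorohexadec‑1‑en‑11‑yl)sulfonyl]benzene F7 (racemic). Reductive desulfonylation (Mg, MeOH, 50 °C) gives 4.

**Further compounds**
F1 | step 4 | 3‑methyl‑4‑(15‑oxohexadecyl)furan‑2,5‑dione | CC(=O)CCCCCCCCCCCCCCC1=C(C)C(=O)OC1=O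
F2 | step 4 | 3‑[(15S)‑15‑hydroxyhexadecyl]‑4‑methylfuran‑2,5‑dione | O[C@@H](C)CCCCCCCCCCCCCCC1=C(C)C(=O)OC1=O
F3 | step 2 | ethyl 2‑oxooctadec‑17‑enoate | C=CCCCCCCCCCCCCCCC(=O)C(=O)OCC
F4 | step 2 | diethyl 2‑(hexadec‑15‑en‑1‑yl)‑2‑hydroxy‑3‑methylbutanedioate | C=CCCCCCCCCCCCCCCC(O)(C(=O)OCC)C(C)C(=O)OCC
F5 | step 2 | 2‑(hexadec‑15‑en‑1‑yl)‑2‑hydroxy‑3‑methylbutanedioic acid | C=CCCCCCCCCCCCCCCC(O)(C(=O)O)C(C)C(=O)O
F6 | step 1 | (undec‑10‑en‑1‑ylsulfonyl)benzene | C=CCCCCCCCCCS(=O)(=O)c1ccccc1
F7 | step 1 | [(16‑chlorohexadec‑1‑en‑11‑yl)sulfonyl]benzene | C=CCCCCCCCCC(CCCCCCl)S(=O)(=O)c1ccccc1
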